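- In a one-step world target would take a fixed share of the substrate lost, but Friday's run gives 7.94% up to 0.417 d and 36.5% between 1.67 d and 3.00 d.

| flask | substrate | first nucleophile | second nucleophile | capture agent | protic impurity | remark | time |
|---|---|---|---|---|---|---|---|
| Friday's | 0.036 M | 0.036 M | 0.0432 M | 0.0027 M | 0.036 M | run made earlier |  |
| Monday's | 0.036 M | 0.036 M | 0.0432 M | 0.0068 M | 0.036 M | run made earlier |  |
| Thursday's | 0.036 M | 0.028 M | 0.0432 M | 0.0108 M | 0.036 M | run made earlier |  |
| gamma | 0.036 M | 0.0120 M | 0.0432 M | 0.00500 M | 0.0360 M |  | 4.0 d |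
| beta | 0.036 M | 0.0360 M | 0.0432 M | 0.0108 M | 0.0360 M |  | 4.0 d |

- Friday's (time / d: target / %, substrate / %): 0.208: 0.9, 88.6; 0.417: 1.7, 78.6; 0.833: 3.7, 61.9; 1.67: 7.6, 38.8; 3.00: 15.0, 18.5
- Monday's (time / d: target / %, substrate / %): 0.208: 0.6, 88.5; 0.417: 1.2, 79.1; 0.833: 3.0, 62.3; 1.67: 7.2, 38.7; 3.00: 14.5, 19.0
- Thursday's (time / d: target / %, substrate / %): 0.250: 0.9, 86.5; 0.625: 2.0, 69.5; 1.25: 3.8, 49.1; 2.08: 7.8, 30.7; 3.00: 12.3, 19.2

(scatter of a reading: 0.3 percentage points)



- which of the two ends with the higher amount of target, in percent of the substrate charged ("neither" if they lie within 2 percentage points) (gamma / beta / neither)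
- target at the end, in percent of the substrate charged, gamma
- target at the end, in percent of the substrate charged, beta

- I assume the second nucleophile competes with the first, so target's rate over the competitor's is S·B/D, with B and D the concentrations of first and second nucleophile and S the selectivity factor.
- Friday's early share, taken on the charges, gives S = 0.104, a reading with its scatter.
- D* = S·B on the charge is 0.00373 M for beta, the crossing level at which the two tie; for gamma it is 0.00124 M. Watch D against these, 8.63% and 2.88% of its charge.
- Monday's substrate reads as a fall at 0.535 /d, so I reckon 7.9 percentage points goes between 3.00 d and 4.0 d in beta and in gamma, and I give target half of it.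
- Starting from Monday's 14.5%, I reckon 18.4% for beta. With a third of that reading, I reckon 8.77% for gamma.
- Leave the capture agent alone: Friday's and Monday's target read 15.0% and 14.5% at 3.00 d. Don't top up second nucleophile, which lifts D back towards or above D*.
- The forecast says beta, with 19.5% for beta and 8.5% for gamma: “Target forms far more slowly”.
- The flasks give beta ahead, 18.6% for beta and 11.0% for gamma, against my 18.4% and 8.77%.

    substrate ⇌ open intermediate (K = 0.187, k = 4.05 × 10⁻⁴ /min)
    first nucleophile + open intermediate → target (k = 0.260 /M/min)
    second nucleophile + open intermediate → other capture product (k = 3.08 /M/min)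
    substrate + target → side product (k = 0.00313 /M/min)
    open intermediate + capture agent → trapped intermediate (k = 0.0544 /M/min)
    second nucleophile + protic impurity → quenched reagent (k = 0.0127 /M/min)

- Neither flask is at rest at 4.00 d. Beta's second nucleophile reads 12.5% at 2.00 d and 1.56% at 4.00 d; gamma's reads 9.24% at 2.00 d and 0.124% at 4.00 d, so both pass their crossing between those times. Substrate left is 11% in beta and 14% in gamma. At 40.0 d target reaches 26.8% in beta and 21.6% in gamma, while beta's other capture product goes from 65.5% to 66.5%.
- In the neighbour of gamma with 0.014 M of protic impurity, D* stays at 2.88% of charge. Its second nucleophile still reads 8.96% at 4.00 d, so it hasn't crossed, and target is 4.57%, less than gamma's 11.0%.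

The earlier runs and the new flask are calculated with made-up constants.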